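**Strategy**

The route rests on reading each 2,2-dimethyl-2H-pyran ring as a disguised coumarin: its quaternary C2, bonded to O1 and carrying both methyl groups, is a former lactone carbonyl carbon. The butenyl linker and its single stereocentre are therefore built on two sturdy limettin units, and one treatment of the (S,E)-bis-coumarin with methyllithium then creates all four C2–CH3 bonds, exposing two phenols and two cis-placed tertiary allylic carbinols without closing any ring. The precursor is thus an 8,8'-linked bis(5,7-dimethoxycoumarin) carrying the E-olefin and the (S)-methine; mild acid finally closes both pyrans.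

Key step: step 6

Assumption: the (R,R) antipode of the diene ligand Ph-bod* [(1R,4R)-2,5-diphenylbicyclo[2.2.2]octa-2,5-diene] is taken to deliver the aryl group to the Si face of C3 of (E)-but-2-enal, which gives the S centre; should a trial run show the opposite sense, the (S,S) antipode is used and nothing else changes.

**Route**

Step 1
Reactants: 1 5,7-dimethoxy-2H-chromen-2-one (limettin); 2 N-iodosuccinimide
Product: 3 8-iodo-5,7-dimethoxy-2H-chromen-2-one
Conditions: NIS (1.05 equiv), TFA (0.3 equiv), MeCN, 0 °C → rt
Reagents that add atoms: N-iodosuccinimide, O=C1CCC(=O)N1I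
Why: Electrophilic aromatic iodination should go to C8, which is ortho to the 7-methoxy and para to the 5-methoxy group and is the most activated and less crowded nuclear position, since the ring oxygen para to C6 donates weakly as part of the lactone.

Step 2
Reactants: 3 8-iodo-5,7-dimethoxy-2H-chromen-2-one; 4 bis(pinacolato)diboron
Product: 5 5,7-dimethoxy-8-(4,4,5,5-tetramethyl-1,3,2-dioxaborolan-2-yl)-2H-chromen-2-one
Conditions: B2pin2 (1.3 equiv), Pd2(dba)3 (2 mol%), XPhos (8 mol%), KOAc (3 equiv), 1,4-dioxane, 90 °C
Reagents that add atoms: bis(pinacolato)diboron, CC1(C)OB(OC1(C)C)B1OC(C)(C)C(C)(C)O1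
Why: Miyaura borylation with a bulky biarylphosphine should tolerate the doubly ortho-substituted iodide, and the weak acetate base leaves the lactone intact.

Step 3
Reactants: 5 5,7-dimethoxy-8-(4,4,5,5-tetramethyl-1,3,2-dioxaborolan-2-yl)-2H-chromen-2-one; 6 (E)-but-2-enal
Product: 7 (S)-3-(5,7-dimethoxy-2-oxo-2H-chromen-8-yl)butanal
Conditions: (E)-but-2-enal (3 equiv), [RhCl(C2H4)2]2 (1.5 mol%), (R,R)-Ph-bod* (3.3 mol%), KOH (0.2 equiv), 1,4-dioxane/H2O 10:1, 40 °C; then 1 M HCl wash
Reagents that add atoms: (E)-but-2-enal, C/C=C/C=O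
Why: Rhodium-catalysed asymmetric 1,4-addition of an arylboron reagent to an enal (Hayashi–Miyaura reaction), in which the chiral diene directs aryl transfer to the Si face of C3 and so sets the S centre, diene ligands favour conjugate over carbonyl addition, and the enal is a far better acceptor than the electron-rich coumarin C3=C4 bond.

Step 4
Reactants: 7 (S)-3-(5,7-dimethoxy-2-oxo-2H-chromen-8-yl)butanal; 3 8-iodo-5,7-dimethoxy-2H-chromen-2-one
Product: 9 (3S)-1,3-bis(5,7-dimethoxy-2-oxo-2H-chromen-8-yl)butan-1-ol (C1 epimer mixture), via aryl-CrCl2 species 8 (not isolated)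
Conditions: 3 (1.5 equiv), CrCl2 (4 equiv), NiCl2 (2 mol%), degassed DMF, rt → 40 °C; then H2O
Reagents that add atoms: 8-iodo-5,7-dimethoxy-2H-chromen-2-one, COc1cc(OC)c2ccc(=O)oc2c1I
Why: Nozaki–Hiyama–Kishi coupling, in which the nickel-activated aryl iodide is passed to chromium as 8 and adds to the aldehyde only, sparing both lactones and the non-epimerisable C3 centre; the new carbinol centre forms without control and is removed in step 5.

Step 5
Reactants: 9 (3S)-1,3-bis(5,7-dimethoxy-2-oxo-2H-chromen-8-yl)butan-1-ol
Product: 11 (S,E)-8,8'-(but-1-ene-1,3-diyl)bis(5,7-dimethoxy-2H-chromen-2-one), via benzylic sulfamate salt 10 (not isolated)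
Conditions: Burgess reagent (1.5 equiv), toluene, rt → 60 °C
Reagents that add atoms: none
Why: Burgess dehydration through the sulfamate 10 can only remove a C2 hydrogen, so both carbinol epimers should converge on the conjugated E-styrene, while the neutral conditions avoid acid- or base-mediated migration of the double bond towards the C3 stereocentre.

Step 6
Reactants: 11 (S,E)-8,8'-(but-1-ene-1,3-diyl)bis(5,7-dimethoxy-2H-chromen-2-one); 12 methyllithium
Product: 14 (3Z,3'Z)-4,4'-{[(S,E)-but-1-ene-1,3-diyl]bis(2-hydroxy-4,6-dimethoxy-3,1-phenylene)}bis(2-methylbut-3-en-2-ol), via bis(cis-enone) dilithium bis-phenoxide 13 (not isolated)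
Conditions: MeLi (6 equiv), THF, −78 → 0 °C; then sat. aq. NH4Cl, 0 °C; crude product taken on
Reagents that add atoms: methyllithium, [Li]C
Why: Each lactone carbonyl C2 is attacked by methyllithium, the tetrahedral lactolate collapses with expulsion of the C8a phenoxide to the cis-aryl methyl enone 13, and a second methyllithium adds to that ketone, so four C–CH3 bonds are made and no ring is closed in this operation. The closest known reaction type is the double 1,2-addition of methyl Grignard or methyllithium reagents to coumarins, which gives cis-2-hydroxycinnamyl tertiary carbinols as precursors of 2,2-dimethyl-2H-chromenes. No new stereocentre arises; the C3=C4 geometry of each coumarin is carried over as the Z-olefin, which keeps each phenol and its carbinol within reach for step 7. The selectivity required is carbonyl (1,2) over conjugate (1,4) attack at both lactones, and it is secured by the hard, unhindered methyl nucleophile at low temperature together with the 5-methoxy group, which shields and deactivates C4. The benzylic, allylic C–H of the stereocentre should survive because methyllithium is a slow carbon base under these conditions and both rings become electron-rich phenoxides as the reaction proceeds.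

Step 7
Reactants: 14 (3Z,3'Z)-4,4'-{[(S,E)-but-1-ene-1,3-diyl]bis(2-hydroxy-4,6-dimethoxy-3,1-phenylene)}bis(2-methylbut-3-en-2-ol)
Product: 15 (S,E)-8,8'-(but-1-ene-1,3-diyl)bis(5,7-dimethoxy-2,2-dimethyl-2H-chromene) (CNP0198894.2)
Conditions: pyridinium p-toluenesulfonate (10 mol%), 4 Å molecular sieves, CH2Cl2, rt
Reagents that add atoms: none
Why: Acid-catalysed cyclodehydration, in which each tertiary allylic carbinol ionises and the neighbouring cis-held phenol oxygen closes the six-membered pyran ring, should proceed under acid too weak to protonate the electron-rich styrene, so the E-olefin and the S centre are untouched.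

**Compound list**

1 | 5,7-dimethoxy-2H-chromen-2-one (limettin) | COc1cc(OC)c2ccc(=O)oc2c1 | starting material
2 | N-iodosuccinimide | O=C1CCC(=O)N1I | starting material
3 | 8-iodo-5,7-dimethoxy-2H-chromen-2-one | COc1cc(OC)c2ccc(=O)oc2c1I | intermediate
4 | bis(pinacolato)diboron | CC1(C)OB(OC1(C)C)B1OC(C)(C)C(C)(C)O1 | starting material
5 | 5,7-dimethoxy-8-(4,4,5,5-tetramethyl-1,3,2-dioxaborolan-2-yl)-2H-chromen-2-one | COc1cc(OC)c2ccc(=O)oc2c1B1OC(C)(C)C(C)(C)O1 | intermediate
6 | (E)-but-2-enal | C/C=C/C=O | starting material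
7 | (S)-3-(5,7-dimethoxy-2-oxo-2H-chromen-8-yl)butanal | O=CC[C@H](C)c1c(OC)cc(OC)c2ccc(=O)oc12 | intermediate
8 | (5,7-dimethoxy-2-oxo-2H-chromen-8-yl)chromium dichloride (trivalent chromium; formed in the flask, not isolated) | COc1cc(OC)c2ccc(=O)oc2c1[Cr](Cl)Cl | intermediate
9 | (3S)-1,3-bis(5,7-dimethoxy-2-oxo-2H-chromen-8-yl)butan-1-ol (C1 epimer mixture) | COc1cc(OC)c(C(O)C[C@H](C)c2c(OC)cc(OC)c3ccc(=O)oc23)c2oc(=O)ccc12 | intermediate
10 | triethylammonium salt of the N-(methoxycarbonyl)sulfamate ester of 9 (formed in the flask, not isolated) | COc1cc(OC)c(C(OS(=O)(=O)[N-]C(=O)OC)C[C@H](C)c2c(OC)cc(OC)c3ccc(=O)oc23)c2oc(=O)ccc12.CC[NH+](CC)CC | intermediate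
11 | (S,E)-8,8'-(but-1-ene-1,3-diyl)bis(5,7-dimethoxy-2H-chromen-2-one) | COc1cc(OC)c(/C=C/[C@H](C)c2c(OC)cc(OC)c3c2oc(=O)cc3)c2c1ccc(=O)o2 | intermediate
12 | methyllithium | [Li]C | starting material
13 | dilithium bis-phenoxide of (3Z,3'Z)-4,4'-{[(S,E)-but-1-ene-1,3-diyl]bis(2-hydroxy-4,6-dimethoxy-3,1-phenylene)}bis(but-3-en-2-one) (formed in the flask, not isolated) | COc1cc(OC)c(/C=C/[C@H](C)c2c(OC)cc(OC)c(/C=C\C(C)=O)c2[O-])c([O-])c1/C=C\C(C)=O.[Li+].[Li+] | intermediate
14 | (3Z,3'Z)-4,4'-{[(S,E)-but-1-ene-1,3-diyl]bis(2-hydroxy-4,6-dimethoxy-3,1-phenylene)}bis(2-methylbut-3-en-2-ol) | COc1cc(OC)c(/C=C/[C@H](C)c2c(OC)cc(OC)c(/C=C\C(C)(C)O)c2O)c(O)c1/C=C\C(C)(C)O | intermediate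
15 | (S,E)-8,8'-(but-1-ene-1,3-diyl)bis(5,7-dimethoxy-2,2-dimethyl-2H-chromene) | COc1cc(OC)c(/C=C/[C@H](C)c2c(OC)cc(OC)c3c2OC(C)(C)C=C3)c2c1C=CC(C)(C)O2 | target

**Step count and risks**

Total step count: 7. Longest linear sequence: 7 steps (1 → 3 → 5 → 7 → 9 → 11 → 14 → 15); iodide 3 is used a second time in step 4.

Steps most likely to fail: step 3, step 4 and step 6.

Step 3. The doubly ortho-oxygenated boronate may lose boron to protonolysis faster than it transfers its aryl group to rhodium, or the crowded aryl may be delivered with poor facial selectivity. The fallback leaves out boron and sets out from iodide 3 and enal 6. A ligand-free, phase-transfer Heck arylation (Pd(OAc)2, Bu4NCl, NaHCO3, DMF, 80 °C) should give (E)-3-(5,7-dimethoxy-2-oxo-2H-chromen-8-yl)but-2-enal F1, in which either olefin geometry is acceptable. Iminium-catalysed transfer hydrogenation then follows, with the Hantzsch ester and the trichloroacetate salt of a chiral 2-tert-butyl-3-methylimidazolidin-4-one (antipode chosen for the S product) in CHCl3 at −30 °C. It should reduce only the enal double bond, both geometries converging on one enantiomer, and the fallback comes back to the route at aldehyde 7.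

Step 4. Oxidative addition and metal-to-metal transfer at the hindered, electron-rich iodide may be too slow, so that the coupling stalls while the iodide is simply reduced. The fallback sets out from iodide 3. Iodine–magnesium exchange with iPrMgCl·LiCl (THF, −40 °C), which tolerates ester-type carbonyls at this temperature, gives (5,7-dimethoxy-2-oxo-2H-chromen-8-yl)magnesium chloride F2. Addition of aldehyde 7 at −40 °C and an aqueous quench bring the fallback back to the route at alcohol 9.

Step 6. Conjugate addition at C4 may compete, or one lactone may stall at the mono-adduct (lactolate) stage, giving mixtures that are hard to separate. The fallback sets out from bis-coumarin 11 and moves the methyl addition to open-chain esters. Both lactones are opened with NaOH (4.2 equiv, THF/MeOH/H2O, rt, dark), the solution is concentrated, and the phenoxide–carboxylate salt is alkylated with allyl bromide in DMF. This gives diallyl (2Z,2'Z)-3,3'-{[(S,E)-but-1-ene-1,3-diyl]bis[2-(allyloxy)-4,6-dimethoxy-3,1-phenylene]}bis(prop-2-enoate) F3. Double addition of MeLi to each cis-ester (THF, −78 °C, then sat. aq. NH4Cl) should give (3Z,3'Z)-4,4'-{[(S,E)-but-1-ene-1,3-diyl]bis[2-(allyloxy)-4,6-dimethoxy-3,1-phenylene]}bis(2-methylbut-3-en-2-ol) F4. Removal of the aryl allyl ethers with Pd(PPh3)4 and morpholine (THF, rt) brings the fallback back to the route at bis-phenol 14.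

**Further compounds**

F1 | step 3 | (E)-3-(5,7-dimethoxy-2-oxo-2H-chromen-8-yl)but-2-enal | C/C(=C\C=O)c1c(OC)cc(OC)c2ccc(=O)oc12
F2 | step 4 | (5,7-dimethoxy-2-oxo-2H-chromen-8-yl)magnesium chloride | COc1cc(OC)c2ccc(=O)oc2c1[Mg]Cl
F3 | step 6 | diallyl (2Z,2'Z)-3,3'-{[(S,E)-but-1-ene-1,3-diyl]bis[2-(allyloxy)-4,6-dimethoxy-3,1-phenylene]}bis(prop-2-enoate) | COc1cc(OC)c(/C=C/[C@H](C)c2c(OC)cc(OC)c(/C=C\C(=O)OCC=C)c2OCC=C)c(OCC=C)c1/C=C\C(=O)OCC=C
F4 | step 6 | (3Z,3'Z)-4,4'-{[(S,E)-but-1-ene-1,3-diyl]bis[2-(allyloxy)-4,6-dimethoxy-3,1-phenylene]}bis(2-methylbut-3-en-2-ol) | COc1cc(OC)c(/C=C/[C@H](C)c2c(OC)cc(OC)c(/C=C\C(C)(C)O)c2OCC=C)c(OCC=C)c1/C=C\C(C)(C)O
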